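The easy step is the reagent: its last portion goes in at 9.00 min, earlier than the first reading at 0.833 h. So every reading shows a flask with its reagent charged.

all flasks: precatalyst 0.1 mol%

| run | substrate | reagent | remark | time |
|---|---|---|---|---|
| blue | 0.23 M | 1.5 equiv (in portions, 4) | run made earlier; portions every 3.0 min |  |
| green | 0.77 M | 1.5 equiv (in portions, 4) | run made earlier; portions every 3.0 min |  |
| north | 0.30 M | 1.50 equiv (in portions, 4) | the portions of reagent follow each other after 3.0 min, the first at the start | 12 h |
| north-west | 0.40 M | 1.50 equiv (in portions, 4) | the portions of reagent follow each other after 3.0 min, the first at the start | 12 h |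
| south-west | 0.60 M | 1.50 equiv (in portions, 4) | the portions of reagent follow each other after 3.0 min, the first at the start | 12 h |
| south | 1.0 M | 1.50 equiv (in portions, 4) | the portions of reagent follow each other after 3.0 min, the first at the start | 12 h |

| run | time / h | target / % | substrate / % |
|---|---|---|---|
| blue | 0.833 | 6.5 | 91.5 |
| blue | 2.50 | 18.9 | 59.8 |
| blue | 4.00 | 21.9 | 38.5 |
| blue | 6.00 | 23.1 | 22.0 |
| blue | 10.0 | 21.7 | 9.1 |
| blue | 12.0 | 21.1 | 5.3 |
| green | 0.833 | 12.8 | 72.1 |
| green | 2.50 | 30.2 | 8.4 |
| green | 4.00 | 32.9 | 0.8 |
| green | 6.00 | 32.8 | 0 |
| green | 10.0 | 32.5 | 0.1 |
| green | 12.0 | 33.4 | 0 |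

(each reading ± 0.3 percentage points)

- [target] at the end for north, north-west, south-west, south, in this order
- the course of these numbers from the first flask to the last (falls, then rises / rises, then falls / falls all the way / rises all the way / hardly changes)

- the analysis behind the earlier runs scatters by 0.3 percentage points, standard deviation
- "hardly changes" means that all values lie within two and a half points (for a concentration: within two and a half percent of the largest)

The next rung is the half-life of the substrate, read between two readings. In the green run it is 0.537 h. In the blue run, read later in its course, it is 2.48 h, which is longer. The last rung is the late change in the target. In the green run the substrate stands at 0.8% after 4.00 h, and from there the target stays flat within the scatter. In the blue run the substrate still stands at 22.0% after 6.00 h, and the target then drops by 2 percentage points up to 12.0 h, against a scatter of 0.3 points.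

So I look for the crossing between flasks that reach a plateau and flasks that are still changing. I carry the plateau share, the overall selectivity of a finished flask: the part of the charged substrate that stands as target once the readings stop moving. The green run gives 32.9%. The blue run ends lower, at 21.1%. I take the plateau share as a ceiling. This is my own reckoning: times the charge, it gives c(target) of 0.0987 M, 0.132 M, 0.197 M and 0.329 M. I expect north and north-west to end below their ceilings, as the blue run did.

The forecast gives 0.074 M, 0.11 M, 0.186 M and 0.35 M, and its course rises all the way, “with some flattening assumed at 1.0 M”. Its south, at 35%, stands higher than my ceiling.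

The flasks end at 0.0799 M, 0.122 M, 0.197 M and 0.327 M, and the course rises all the way, so the forecast holds within its margin.

    reagent + free catalyst → catalyst intermediate A (k = 0.478 M⁻¹ s⁻¹)
    catalyst intermediate B ⇌ catalyst intermediate C (K = 0.450, k = 1.29 s⁻¹)
    substrate + target → side product (k = 7.08 × 10⁻⁴ M⁻¹ s⁻¹)
    catalyst intermediate C → free catalyst + target (k = 52.3 s⁻¹)
    substrate + catalyst intermediate A ⇌ catalyst intermediate B (K = 0.860 M⁻¹, k = 1.83 M⁻¹ s⁻¹)
    precatalyst → free catalyst (k = 3.49 × 10⁻⁴ s⁻¹)
    free catalyst → spent catalyst (k = 1.87 × 10⁻⁴ s⁻¹)

At the end, spent catalyst makes up 71.1% of the catalyst charged in north, more than the 23.1% in south. The plateau share gives 0.329 M for south, which ends at 0.327 M. North ends 0.0188 M below its ceiling. For the row to fall at its last step, south's share would have to lie under 19.7%, and it stands at 32.7%.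

The readings come from a simulation on assumed constants, noise included.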